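**Strategy.** The depside is cut at its aryl ester into a ring A acid and a ring B phenol, and the route rests on building ring B through an aryne. In ring B the C6 pentyl group and the C1 carboxyl carbon sit on adjacent ring atoms, with the C2 methoxy group on the other side of C1. This contiguous pattern is what a 3-methoxybenzyne gives when it takes up a carbon nucleophile and then an electrophile. A single flask operation thus turns the TIPS ether of 3-fluoro-5-methoxyphenol, pentyllithium and carbon dioxide into the complete ring B acid, with its methyl ether and masked phenol already distinguished. Ring A comes from divarinol, and all benzyl groups leave together at the end.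

Key step: step 3

Remark: the target has no stereocentre, so no stereocontrol is needed; each ring is numbered from its carboxyl-bearing carbon (C1), and pentyllithium is prepared and titrated just before use.

**Step 1**
Reactants: 1 3-fluoro-5-methoxyphenol
Product: 2 (3-fluoro-5-methoxyphenoxy)triisopropylsilane
Conditions: TIPSCl (1.2 equiv), imidazole (2 equiv), DMF, rt
Reagents that add atoms: chlorotriisopropylsilane (TIPSCl), CC(C)[Si](Cl)(C(C)C)C(C)C
Why: Imidazole-promoted silylation of a phenol (silyl ether formation) should be clean, and the bulky TIPS group both masks the acidic OH and shields its two neighbouring ring positions from the later lithiation.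

**Step 2**
Reactants: 3 1-bromopentane
Product: 4 pentyllithium (titrated ether solution)
Conditions: Li wire (about 1% Na, 2.2 equiv), Et2O, −15 °C, argon; filter, titrate
Reagents that add atoms: lithium, [Li]
Why: Reductive lithiation of a primary alkyl bromide by lithium metal in ether is the classical preparation of n-alkyllithiums, and the low temperature should hold back Wurtz coupling.

**Step 3**
Reactants: 2 (3-fluoro-5-methoxyphenoxy)triisopropylsilane; 4 pentyllithium; 5 carbon dioxide
Product: 9 2-methoxy-6-pentyl-4-(triisopropylsilyloxy)benzoic acid, via ortho-lithiated fluoroarene 6 (not isolated), via 3-methoxy-5-silyloxybenzyne 7 (not isolated), via aryllithium adduct 8 (not isolated)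
Conditions: 4 (3 equiv), THF–Et2O, −78 °C, 1 h; −78 → −10 °C over 2 h; recool to −78 °C, CO2 gas (excess); aq. HCl
Reagents that add atoms: none
Why: Pentyllithium first lithiates 2 at the one ring C–H flanked by fluorine and methoxy (directed ortho-metalation) to give 6, which on warming expels LiF to form aryne 7; a further equivalent of pentyllithium then adds across the strained triple bond (carbolithiation) to give 8, and CO2 carboxylates that aryllithium. The closest known reaction type is the addition of alkyllithiums to the 3-methoxybenzyne generated from 3-fluoroanisole with carboxylation in the same flask, an established entry to 6-alkyl-2-methoxybenzoic acids. No ring is closed and no stereocentre is created. Site selectivity of the lithiation should be secured by the combined acidifying effect of F and OMe on the C–H between them and by the bulky TIPS ether, which neither coordinates lithium nor leaves room at its two neighbouring positions. Regioselectivity of the addition should be secured by the methoxy group next to the aryne, whose inductive pull distorts the triple bond and stabilises negative charge on the adjacent carbon, so the pentyl group enters meta to OMe and lithium ends up between OMe and pentyl. Chemoselectivity relies on excess pentyllithium outrunning the less nucleophilic aryllithiums 6 and 8 for the aryne, and on the doubly flanked lithium carboxylate resisting a second addition.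

**Step 4**
Reactants: 9 2-methoxy-6-pentyl-4-(triisopropylsilyloxy)benzoic acid
Product: 10 benzyl 2-methoxy-6-pentyl-4-(triisopropylsilyloxy)benzoate
Conditions: BnBr (1.2 equiv), KHCO3 (1.5 equiv), DMF, rt
Reagents that add atoms: benzyl bromide, BrCc1ccccc1
Why: O-alkylation of the carboxylate (SN2 on benzyl bromide) takes place away from the hindered carbonyl carbon, so the two ortho substituents should not matter, and bicarbonate is too mild to cleave the aryl silyl ether.

**Step 5**
Reactants: 10 benzyl 2-methoxy-6-pentyl-4-(triisopropylsilyloxy)benzoate
Product: 11 benzyl 4-hydroxy-2-methoxy-6-pentylbenzoate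
Conditions: TBAF (1.1 equiv), AcOH (1.1 equiv), THF, 0 °C
Reagents that add atoms: none
Why: Fluoride-mediated desilylation is driven by the strong Si–F bond, and the acetic acid buffer protonates the phenoxide as it forms so that the benzyl ester is left alone.

**Step 6**
Reactants: 12 5-propylresorcinol (divarinol)
Product: 14 2,4-dihydroxy-6-propylbenzaldehyde, via aryl iminium chloride 13 (not isolated)
Conditions: POCl3 (1.2 equiv), DMF, 0 °C → rt; then H2O, 50 °C
Reagents that add atoms: N,N-dimethylformamide, CN(C)C=O (formyl carbon); water, O (aldehyde oxygen)
Why: Vilsmeier–Haack formylation of a 5-alkylresorcinol should go para to one hydroxyl and ortho to the other, beside the alkyl chain, rather than at the more congested carbon between the two hydroxyls, as is well established for orcinol and olivetol.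

**Step 7**
Reactants: 14 2,4-dihydroxy-6-propylbenzaldehyde
Product: 15 2-hydroxy-4-methoxy-6-propylbenzaldehyde
Conditions: MeI (1.05 equiv), K2CO3 (1.0 equiv), acetone, rt
Reagents that add atoms: iodomethane, CI
Why: In this Williamson ether synthesis the C4 hydroxyl (para to the formyl group) is the more acidic and is free, whereas the C2 hydroxyl is tied up in a hydrogen bond to the formyl oxygen, so one equivalent of iodomethane should methylate C4–OH only.

**Step 8**
Reactants: 15 2-hydroxy-4-methoxy-6-propylbenzaldehyde
Product: 16 2-benzyloxy-4-methoxy-6-propylbenzaldehyde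
Conditions: BnBr (1.2 equiv), K2CO3 (2 equiv), DMF, 60 °C
Reagents that add atoms: benzyl bromide, BrCc1ccccc1
Why: Williamson benzylation of the remaining chelated phenol needs only the more forcing DMF and heat conditions, and nothing else in the molecule can be alkylated.

**Step 9**
Reactants: 16 2-benzyloxy-4-methoxy-6-propylbenzaldehyde
Product: 17 2-benzyloxy-4-methoxy-6-propylbenzoic acid
Conditions: NaClO2, NaH2PO4, 2-methyl-2-butene (excess), t-BuOH–H2O, rt
Reagents that add atoms: sodium chlorite, [Na+].[O-]Cl=O
Why: The Pinnick oxidation converts an aryl aldehyde into the acid without touching benzyl or methyl ethers, and the alkene scavenger removes hypochlorous acid before it can chlorinate the electron-rich ring.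

**Step 10**
Reactants: 17 2-benzyloxy-4-methoxy-6-propylbenzoic acid; 11 benzyl 4-hydroxy-2-methoxy-6-pentylbenzoate
Product: 19 benzyl 4-[(2-benzyloxy-4-methoxy-6-propylbenzoyl)oxy]-2-methoxy-6-pentylbenzoate, via acid chloride 18 (not isolated)
Conditions: (COCl)2, DMF (cat.), CH2Cl2, 0 °C → rt, evaporate; then 11, Et3N, DMAP (cat.), CH2Cl2, 0 °C → rt
Reagents that add atoms: oxalyl chloride, O=C(Cl)C(=O)Cl (supplies only the chlorine of intermediate 18)
Why: Acid chloride formation followed by DMAP-catalysed acylation of a phenol (nucleophilic acyl substitution) should give the depside ester, since the C4 phenol of 11 is the only free nucleophile and the electron-rich aroyl chloride is activated further as its acylpyridinium salt.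

**Step 11**
Reactants: 19 benzyl 4-[(2-benzyloxy-4-methoxy-6-propylbenzoyl)oxy]-2-methoxy-6-pentylbenzoate
Product: 20 4-[(2-hydroxy-4-methoxy-6-propylbenzoyl)oxy]-2-methoxy-6-pentylbenzoic acid (target)
Conditions: H2 (1 atm), 10% Pd/C, EtOAc, rt
Reagents that add atoms: none
Why: Catalytic hydrogenolysis cleaves the benzylic C–O bonds of the benzyl ester and the benzyl ether in one operation, while the aryl ester link between the rings has no benzylic C–O bond and should survive.

**Compound list**
1 | 3-fluoro-5-methoxyphenol | COc1cc(O)cc(F)c1 | starting material
2 | (3-fluoro-5-methoxyphenoxy)triisopropylsilane | COc1cc(F)cc(O[Si](C(C)C)(C(C)C)C(C)C)c1 | intermediate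
3 | 1-bromopentane | CCCCCBr | starting material
4 | pentyllithium | [Li]CCCCC | intermediate
5 | carbon dioxide | O=C=O | starting material
6 | [2-fluoro-6-methoxy-4-(triisopropylsilyloxy)phenyl]lithium (formed in the flask) | COc1cc(O[Si](C(C)C)(C(C)C)C(C)C)cc(F)c1[Li] | intermediate
7 | 3-methoxy-5-(triisopropylsilyloxy)benzyne (formed in the flask) | COC1=CC(O[Si](C(C)C)(C(C)C)C(C)C)=CC#C1 | intermediate
8 | [2-methoxy-6-pentyl-4-(triisopropylsilyloxy)phenyl]lithium (formed in the flask) | CCCCCc1cc(O[Si](C(C)C)(C(C)C)C(C)C)cc(OC)c1[Li] | intermediate
9 | 2-methoxy-6-pentyl-4-(triisopropylsilyloxy)benzoic acid | CCCCCc1cc(O[Si](C(C)C)(C(C)C)C(C)C)cc(OC)c1C(=O)O | intermediate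
10 | benzyl 2-methoxy-6-pentyl-4-(triisopropylsilyloxy)benzoate | CCCCCc1cc(O[Si](C(C)C)(C(C)C)C(C)C)cc(OC)c1C(=O)OCc1ccccc1 | intermediate
11 | benzyl 4-hydroxy-2-methoxy-6-pentylbenzoate | CCCCCc1cc(O)cc(OC)c1C(=O)OCc1ccccc1 | intermediate
12 | 5-propylresorcinol (divarinol) | CCCc1cc(O)cc(O)c1 | starting material
13 | N-[(2,4-dihydroxy-6-propylphenyl)methylidene]-N-methylmethanaminium chloride (formed in the flask) | CCCc1cc(O)cc(O)c1C=[N+](C)C.[Cl-] | intermediate
14 | 2,4-dihydroxy-6-propylbenzaldehyde | CCCc1cc(O)cc(O)c1C=O | intermediate
15 | 2-hydroxy-4-methoxy-6-propylbenzaldehyde | CCCc1cc(OC)cc(O)c1C=O | intermediate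
16 | 2-benzyloxy-4-methoxy-6-propylbenzaldehyde | CCCc1cc(OC)cc(OCc2ccccc2)c1C=O | intermediate
17 | 2-benzyloxy-4-methoxy-6-propylbenzoic acid | CCCc1cc(OC)cc(OCc2ccccc2)c1C(=O)O | intermediate
18 | 2-benzyloxy-4-methoxy-6-propylbenzoyl chloride (formed in the flask) | CCCc1cc(OC)cc(OCc2ccccc2)c1C(=O)Cl | intermediate
19 | benzyl 4-[(2-benzyloxy-4-methoxy-6-propylbenzoyl)oxy]-2-methoxy-6-pentylbenzoate | CCCCCc1cc(OC(=O)c2c(OCc3ccccc3)cc(OC)cc2CCC)cc(OC)c1C(=O)OCc1ccccc1 | intermediate
20 | 4-[(2-hydroxy-4-methoxy-6-propylbenzoyl)oxy]-2-methoxy-6-pentylbenzoic acid | CCCCCc1cc(OC(=O)c2c(O)cc(OC)cc2CCC)cc(OC)c1C(=O)O | target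

**Step count.** Total: 11 steps. Longest linear sequence: 6 steps (1 → 2 → 9 → 10 → 11 → 19 → 20; the ring A branch 12 → 14 → 15 → 16 → 17 → 19 → 20 is equally long).

**Steps most likely to fail**

Step 3. The aryne may be captured by the lithiated fluoroarene or by the product aryllithium instead of pentyllithium, giving biaryl coupling. Some lithiation beside the silyl ether would also lead to the regioisomeric aryne. The fallback avoids the aryne and reverses the order of bond formation. It sets out from 2, which is lithiated with LDA in THF at −78 °C and carboxylated with CO2 at that temperature, before any fluoride loss, to give 2-fluoro-6-methoxy-4-(triisopropylsilyloxy)benzoic acid F1. Treating F1 with pentyllithium 4 (about 3 equiv, THF, −78 → 0 °C) should then displace the ortho fluoride by carboxylate-directed nucleophilic aromatic substitution (addition–elimination on the unprotected 2-fluorobenzoate, fluoride being a better leaving group than methoxide). This returns to the route at 9.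

Step 10. Addition–elimination at the doubly ortho-substituted aroyl chloride may be slow, and the ortho benzyl ether may be partly lost to HCl while the chloride is made. The fallback sets out from 17 and 11 and joins them by dehydrative coupling with trifluoroacetic anhydride in toluene at rt. The acid forms 2-benzyloxy-4-methoxy-6-propylbenzoic trifluoroacetic anhydride F2, which ionises to a linear aroylium ion that is insensitive to ortho hindrance and O-acylates phenol 11. This returns to the route at 19.

Step 7. Methylation may not stop cleanly after the first hydroxyl, so that alkylation of the chelated C2 hydroxyl gives mixtures. The fallback sets out from 14, which is methylated exhaustively (MeI excess, K2CO3, DMF) to 2,4-dimethoxy-6-propylbenzaldehyde F3. The methyl ether ortho to the formyl group is then cleaved selectively with BCl3 (CH2Cl2, −78 → 0 °C), where chelation of boron between the formyl oxygen and the ortho ether oxygen directs the dealkylation. This returns to the route at 15.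

**Further compounds**
F1 | step 3 | 2-fluoro-6-methoxy-4-(triisopropylsilyloxy)benzoic acid | COc1cc(O[Si](C(C)C)(C(C)C)C(C)C)cc(F)c1C(=O)O
F2 | step 10 | 2-benzyloxy-4-methoxy-6-propylbenzoic trifluoroacetic anhydride | CCCc1cc(OC)cc(OCc2ccccc2)c1C(=O)OC(=O)C(F)(F)F
F3 | step 7 | 2,4-dimethoxy-6-propylbenzaldehyde | CCCc1cc(OC)cc(OC)c1C=O
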